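Ring C is disconnected at C8, the lone methylene between the oxygenated C7 and C9, which sit on the fully substituted C6 and C10. Without C8, ring C shrinks to a six-membered, non-enolisable α-diketone bridging C5 and C10 of the cyclobutane (ring B), which a pinacol coupling can close. In the key step trimethylsilyldiazomethane and BF3·OEt2 insert one carbon between the two carbonyls by addition and acyl shift, forming C7–C8 and C8–C9 and enlarging the ring to ring C in one operation. The precursor already carries the C3 methyl group and C1 as a silyl ether; its cage comes from a ketene [2+2] cycloaddition and a tethered aldol.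

Key step: step 16

Atom numbering used throughout: C1 is the ring A ketone carbon, C2 its CH2, C3 the methyl-bearing CH; C4–C5–C11–C10 is the cyclobutane (ring B; C10 carries a methyl, C11 is bonded to C1); C6 is the gem-dimethyl carbon, C7 and C9 the ester carbons, C8 the CH2 between them (ring C).

Assumptions:
- Methyl hydrogen (R)-3-methylglutarate is taken as a purchasable chiral-pool half-ester (otherwise one desymmetrisation step from 3-methylglutaric anhydride).
- The pinacol diol of step 14 is drawn as one cis isomer; its two carbinol configurations are erased in step 15.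
- C8 of the silylated intermediate of step 16 is not a defined stereocentre.

Design remark: the ring C carbons on C5 and C10 must both lie on the face of ring B opposite ring A. A species that opens the central bond of a ring-A-bridged bicyclo[1.1.0]butane enters from the rear of that bond and ends on the ring A side. The cage is therefore built by a ketene [2+2] cycloaddition (alkene geometry fixes C10) and a tethered aldol (the tether fixes C5).

Step 1
Reactants: 1 tert-butyldimethyl(prop-2-yn-1-yloxy)silane
Product: 3 (E)-tert-butyl[(3-iodo-2-methylprop-2-en-1-yl)oxy]dimethylsilane, via alkenylalane 2 (not isolated)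
Conditions: Me3Al, Cp2ZrCl2 (0.25 equiv), CH2Cl2, 0 °C to rt; then I2, THF, −30 °C
Reagents that add atoms: trimethylaluminium, C[Al](C)C; iodine, II
Why: Negishi carboalumination adds CH3 and Al syn across the terminal alkyne with Al on the terminal carbon, and iodinolysis with retention should give the E iodide, in which the iodine (future C1 position) is trans to the CH2O carbon C9.

Step 2
Reactants: 4 methyl hydrogen (R)-3-methylglutarate
Product: 5 methyl (3S)-5-chloro-3-methyl-5-oxopentanoate
Conditions: (COCl)2, N,N-dimethylformamide (cat.), CH2Cl2, 0 °C to rt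
Reagents that add atoms: oxalyl chloride, ClC(=O)C(=O)Cl
Why: Acid chloride formation through the chloroiminium (Vilsmeier-type) activator leaves C3 untouched; the descriptor changes only because the CIP priorities change.

Step 3
Reactants: 3 (E)-alkenyl iodide; 5 acid chloride
Product: 8 methyl (3R,6E)-8-(tert-butyldimethylsilyloxy)-3,7-dimethyl-5-oxooct-6-enoate, via alkenyllithium 6 (not isolated), via alkenylzinc chloride 7 (not isolated)
Conditions: 3, t-BuLi (2 equiv), Et2O, −78 °C; ZnCl2, THF; then 5, Pd(PPh3)4 (5 mol %), THF, 0 °C to rt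
Reagents that add atoms: none
Why: Iodine–lithium exchange and transmetalation to zinc retain the alkene geometry, and Negishi acylation of the alkenylzinc by the acid chloride should give the enone (C1–C11 bond) without touching the methyl ester.

Step 4
Reactants: 8 enone
Product: 9 methyl (3R,5S,6E)-8-(tert-butyldimethylsilyloxy)-5-hydroxy-3,7-dimethyloct-6-enoate
Conditions: (R)-2-methyl-CBS-oxazaborolidine [(3aR)-1-methyl-3,3-diphenyltetrahydro-1H,3H-pyrrolo[1,2-c][1,3,2]oxazaborole] (0.2 equiv), catecholborane, toluene, −78 °C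
Reagents that add atoms: none
Why: Corey–Bakshi–Shibata reduction with the alkenyl group as the large substituent should give the 5S carbinol (future C1) by 1,2-reduction under catalyst control.

Step 5
Reactants: 9 allylic alcohol
Product: 10 methyl (3R,5S,6E)-5,8-bis(tert-butyldimethylsilyloxy)-3,7-dimethyloct-6-enoate
Conditions: TBSOTf, 2,6-lutidine, CH2Cl2, −78 to 0 °C
Reagents that add atoms: tert-butyldimethylsilyl trifluoromethanesulfonate, CC(C)(C)[Si](C)(C)OS(=O)(=O)C(F)(F)F
Why: Silylation of the secondary allylic alcohol with a silyl triflate and a hindered base; no stereocentre is involved.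

Step 6
Reactants: 10 bis-silyl ether ester
Product: 11 (3R,5S,6E)-5,8-bis(tert-butyldimethylsilyloxy)-3,7-dimethyloct-6-enoic acid
Conditions: LiOH, THF/MeOH/H2O, rt; then 1 M HCl to pH 3, 0 °C
Reagents that add atoms: lithium hydroxide, [Li+].[OH-]
Why: Saponification of the unhindered methyl ester; both silyl ethers tolerate aqueous base and a brief cold acidification.

Step 7
Reactants: 11 acid
Product: 13 2-(tert-butyldimethylsilyloxy)-7-[(tert-butyldimethylsilyloxy)methyl]-4,7-dimethylbicyclo[3.1.1]heptan-6-one (rings A and B; C5 is the ketone), via ketene 12 (not isolated)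
Conditions: 2-chloro-1-methylpyridinium iodide, Et3N, MeCN, reflux, slow addition of 11
Reagents that add atoms: none
Why: The activated acid eliminates to the ketene, which undergoes a thermal intramolecular ketene–alkene [2+2] cycloaddition (C5 to C11 at the less substituted alkene carbon, C4 to C10) giving the bridged cyclobutanone; addition is suprafacial on the E alkene, so C9 lands on the face of ring B opposite ring A, while allylic 1,3-strain with the C10 methyl keeps C1–H in the alkene plane, so that the C1 silyloxy group and, in the matched case, the C3 methyl both end on the C5 side, away from the C10 methyl, which sets C4, C10 and C11.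

Step 8
Reactants: 13 cyclobutanone
Product: 14 2-(tert-butyldimethylsilyloxy)-7-(hydroxymethyl)-4,7-dimethylbicyclo[3.1.1]heptan-6-one
Conditions: HF·pyridine, pyridine, THF, 0 °C
Reagents that add atoms: none
Why: Selective desilylation: under buffered fluoride the primary silyl ether at C9 should be cleaved faster than the hindered secondary one at C1.

Step 9
Reactants: 14 primary alcohol; 15 2-methylpropanoyl chloride
Product: 16 isobutyrate ester of 14 at the C9 oxygen
Conditions: 15, pyridine, 4-(dimethylamino)pyridine (cat.), CH2Cl2, 0 °C to rt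
Reagents that add atoms: none
Why: Nucleophile-catalysed acylation of the primary alcohol places the isobutyryl unit (future C6, C7 and the gem-dimethyl group) on the C9 oxygen as a tether.

Step 10
Reactants: 16 isobutyrate
Product: 19 tricyclic lactone carrying the methyl oxalate of the C5 tertiary alcohol, via potassium enolate 17 (not isolated), via potassium aldolate 18 (not isolated)
Conditions: KN(SiMe3)2, THF, −78 °C; then ClC(O)CO2Me, −78 to −20 °C
Reagents that add atoms: methyl chlorooxalate, COC(=O)C(=O)Cl
Why: Intramolecular aldol addition of the ester enolate to the non-enolisable cyclobutanone forms C5–C6 and the quaternary C6; the C9 tether can reach only the face of C5 opposite ring A, which fixes C5, and the alkoxide is trapped as the oxalate before retro-aldol.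

Step 11
Reactants: 19 oxalate
Product: 20 tricyclic lactone with C5–H (C7 lactone carbonyl, C9 as OCH2)
Conditions: Bu3SnH, 2,2'-azobis(2-methylpropionitrile) (cat.), toluene, 110 °C
Reagents that add atoms: none
Why: Barton–McCombie-type radical deoxygenation of a tertiary methyl oxalate; the C5 radical can accept hydrogen only on its outer face because the inner position is held by the C5–C6 ring bond.

Step 12
Reactants: 20 lactone
Product: 21 diol (C7 and C9 as CH2OH)
Conditions: LiAlH4, THF, 0 °C to rt
Reagents that add atoms: none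
Why: Hydride reduction of the lactone to the diol; the silyl ether is inert.

Step 13
Reactants: 21 diol
Product: 22 dialdehyde (C7 and C9 as CHO)
Conditions: (COCl)2, DMSO, CH2Cl2, −78 °C; Et3N, −78 to 0 °C
Reagents that add atoms: none
Why: Swern oxidation of both primary alcohols to non-enolisable aldehydes, each on a quaternary carbon.

Step 14
Reactants: 22 dialdehyde
Product: 23 tricyclic cis-7,9-diol (six-membered ring through the new C7–C9 bond)
Conditions: SmI2, THF, t-BuOH, −78 °C to rt
Reagents that add atoms: none
Why: Samarium diiodide pinacol coupling of two aldehydes held side by side on one face of ring B forms C7–C9 and the six-membered ring; the diol configuration is irrelevant because both carbinols are oxidised next.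

Step 15
Reactants: 23 cis-diol
Product: 24 (1S,3R,4S,5S,10R,11R)-1-(tert-butyldimethylsilyloxy) six-ring α-diketone cage (C7 bonded directly to C9)
Conditions: (COCl)2, DMSO, CH2Cl2, −78 °C; Et3N
Reagents that add atoms: none
Why: Swern oxidation converts the 1,2-diol into the 1,2-diketone without C–C cleavage; C6 and C10 are quaternary, so the diketone cannot enolise.

Step 16
Reactants: 24 α-diketone; 25 trimethylsilyldiazomethane
Product: 27 (1S,3R,4S,5S,10R,11R)-1-(tert-butyldimethylsilyloxy) tricyclic C7,C9 β-diketone (ring C complete), via C8-silyl diketone 26 (not isolated)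
Conditions: 25 (1.1 equiv), BF3·OEt2 (1.1 equiv), CH2Cl2, −78 to −40 °C; then sat. aq. NaHCO3, SiO2
Reagents that add atoms: none
Why: BF3 activates one carbonyl, the diazo carbon adds to it, and loss of N2 from the diazonium is accompanied by a 1,2-shift of the neighbouring acyl carbon, so the new carbon lands between C7 and C9; the C8–Si bond of 26 is cleaved on aqueous work-up. This is a Tiffeneau–Demjanov-type diazoalkane homologation, the reaction by which cyclic 1,2-diketones are enlarged to 1,3-diketones. Ring C is closed by ring enlargement of the six-membered diketone ring through this migration, not by an end-to-end cyclisation. No stereocentre is formed. The step needs acyl rather than alkyl migration and a single insertion: the acyl carbon is the better migrating group, attack at either carbonyl gives the same product, and the silylated 1,3-diketone is much less electrophilic than the α-diketone, which should protect it from a second insertion when about one equivalent of 25 is used.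

Step 17
Reactants: 27 β-diketone
Product: 28 (9R)-9-hydroxy-7-ketone
Conditions: (S)-2-methyl-CBS-oxazaborolidine [(3aS)-1-methyl-3,3-diphenyltetrahydro-1H,3H-pyrrolo[1,2-c][1,3,2]oxazaborole] (1 equiv), BH3·SMe2 (0.6 equiv), THF, −20 °C
Reagents that add atoms: none
Why: Corey–Bakshi–Shibata reduction with quaternary C10 as the large and C8H2 as the small substituent should give the 9R alcohol (oxygen toward C11); C9 should react first because C7 is shielded on both faces by the gem-dimethyl group.

Step 18
Reactants: 28 hydroxy ketone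
Product: 29 (7R,9R)-7,9-diol (anti)
Conditions: Me4NBH(OAc)3, MeCN/AcOH, −30 °C
Reagents that add atoms: none
Why: Evans–Saksena reduction: the C9 hydroxyl binds boron and delivers hydride intramolecularly to its own face of the C7 carbonyl, so the new hydroxyl ends up trans to it (7R).

Step 19
Reactants: 29 (7R,9R)-7,9-diol; 30 angelic acid (two molecules are taken up, one per hydroxyl)
Product: 31 7,9-bis-angelate with C1 silyl ether
Conditions: 30 (6 equiv), 2,4,6-trichlorobenzoyl chloride (6 equiv), Et3N (6 equiv), toluene, rt; then 29, toluene, 80 °C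
Reagents that add atoms: angelic acid (the second equivalent), C/C=C(/C)C(=O)O
Why: Yamaguchi-type esterification through the preformed angelic 2,4,6-trichlorobenzoic mixed anhydride, used in excess without a nucleophilic amine catalyst, should acylate both hindered secondary hydroxyls (C7 and C9) in one operation while avoiding the base-mediated Z to E isomerisation that would turn the angelates into tiglates.

Step 20
Reactants: 31 bis-angelate silyl ether
Product: 32 7,9-bis-angelate with free C1 hydroxyl
Conditions: HF·pyridine, THF, 0 °C to rt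
Reagents that add atoms: none
Why: Fluoride-mediated desilylation under mildly acidic conditions, to which the angelate esters are stable.

Step 21
Reactants: 32 C1 alcohol
Product: 33 CNP0283599.1 (target)
Conditions: Dess–Martin periodinane, NaHCO3, CH2Cl2, rt
Reagents that add atoms: none
Why: Dess–Martin oxidation of the secondary alcohol to the C1 ketone under buffered conditions; C11 is a bridgehead and cannot epimerise, and C3 is not adjacent to the carbonyl.

Compound list
1 | tert-butyldimethyl(prop-2-yn-1-yloxy)silane | C#CCO[Si](C)(C)C(C)(C)C | starting material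
2 | (E)-[3-(tert-butyldimethylsilyloxy)-2-methylprop-1-enyl]dimethylalane | C[Al](C)/C=C(\C)CO[Si](C)(C)C(C)(C)C | intermediate
3 | (E)-tert-butyl[(3-iodo-2-methylprop-2-en-1-yl)oxy]dimethylsilane | I/C=C(\C)CO[Si](C)(C)C(C)(C)C | intermediate
4 | methyl hydrogen (R)-3-methylglutarate, (3R)-5-methoxy-3-methyl-5-oxopentanoic acid | COC(=O)C[C@H](C)CC(=O)O | starting material
5 | methyl (3S)-5-chloro-3-methyl-5-oxopentanoate | COC(=O)C[C@H](C)CC(=O)Cl | intermediate
6 | (E)-[3-(tert-butyldimethylsilyloxy)-2-methylprop-1-enyl]lithium | [Li]/C=C(\C)CO[Si](C)(C)C(C)(C)C | intermediate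
7 | (E)-[3-(tert-butyldimethylsilyloxy)-2-methylprop-1-enyl]zinc chloride | Cl[Zn]/C=C(\C)CO[Si](C)(C)C(C)(C)C | intermediate
8 | methyl (3R,6E)-8-(tert-butyldimethylsilyloxy)-3,7-dimethyl-5-oxooct-6-enoate | COC(=O)C[C@H](C)CC(=O)/C=C(\C)CO[Si](C)(C)C(C)(C)C | intermediate
9 | methyl (3R,5S,6E)-8-(tert-butyldimethylsilyloxy)-5-hydroxy-3,7-dimethyloct-6-enoate | COC(=O)C[C@H](C)C[C@H](O)/C=C(\C)CO[Si](C)(C)C(C)(C)C | intermediate
10 | methyl (3R,5S,6E)-5,8-bis(tert-butyldimethylsilyloxy)-3,7-dimethyloct-6-enoate | COC(=O)C[C@H](C)C[C@H](O[Si](C)(C)C(C)(C)C)/C=C(\C)CO[Si](C)(C)C(C)(C)C | intermediate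
11 | (3R,5S,6E)-5,8-bis(tert-butyldimethylsilyloxy)-3,7-dimethyloct-6-enoic acid | OC(=O)C[C@H](C)C[C@H](O[Si](C)(C)C(C)(C)C)/C=C(\C)CO[Si](C)(C)C(C)(C)C | intermediate
12 | (3R,5S,6E)-5,8-bis(tert-butyldimethylsilyloxy)-3,7-dimethylocta-1,6-dien-1-one (ketene) | O=C=C[C@H](C)C[C@H](O[Si](C)(C)C(C)(C)C)/C=C(\C)CO[Si](C)(C)C(C)(C)C | intermediate
13 | bicyclo[3.1.1]heptan-6-one of rings A and B: C5 ketone, C1 OTBS (S), C3 methyl (R), C10 methyl and CH2OTBS, the CH2OTBS on the face of ring B opposite ring A | O=C1[C@@H]2[C@H](C)C[C@H](O[Si](C)(C)C(C)(C)C)[C@H]1[C@]2(C)CO[Si](C)(C)C(C)(C)C | intermediate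
14 | primary alcohol from 13 (C9 as CH2OH) | O=C1[C@@H]2[C@H](C)C[C@H](O[Si](C)(C)C(C)(C)C)[C@H]1[C@]2(C)CO | intermediate
15 | 2-methylpropanoyl chloride (isobutyryl chloride) | CC(C)C(=O)Cl | starting material
16 | isobutyrate of 14 | O=C1[C@@H]2[C@H](C)C[C@H](O[Si](C)(C)C(C)(C)C)[C@H]1[C@]2(C)COC(=O)C(C)C | intermediate
17 | potassium ester enolate of 16 | [K+].O=C1[C@@H]2[C@H](C)C[C@H](O[Si](C)(C)C(C)(C)C)[C@H]1[C@]2(C)COC([O-])=C(C)C | intermediate
18 | potassium aldolate: tricyclic lactone with C5 alkoxide on the outer face | [K+].O=C1OC[C@@]2(C)[C@@H]3[C@@H](O[Si](C)(C)C(C)(C)C)C[C@@H](C)[C@H]2[C@]3([O-])C1(C)C | intermediate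
19 | tricyclic lactone, methyl oxalate of the C5 tertiary alcohol | O=C1OC[C@@]2(C)[C@@H]3[C@@H](O[Si](C)(C)C(C)(C)C)C[C@@H](C)[C@H]2[C@]3(OC(=O)C(=O)OC)C1(C)C | intermediate
20 | tricyclic lactone with C5–H (C5–C6 bond on the face of ring B opposite ring A) | O=C1OC[C@@]2(C)[C@@H]3[C@@H](O[Si](C)(C)C(C)(C)C)C[C@@H](C)[C@H]2[C@@H]3C1(C)C | intermediate
21 | diol: C5–C(CH3)2–CH2OH and C10–CH2OH | OCC(C)(C)[C@H]1[C@@H]2[C@H](C)C[C@H](O[Si](C)(C)C(C)(C)C)[C@H]1[C@]2(C)CO | intermediate
22 | dialdehyde: C7 and C9 as CHO | O=CC(C)(C)[C@H]1[C@@H]2[C@H](C)C[C@H](O[Si](C)(C)C(C)(C)C)[C@H]1[C@]2(C)C=O | intermediate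
23 | tricyclic cis-7,9-diol, six-membered ring through C7–C9 (cis isomer drawn with both hydroxyls toward C11) | O[C@H]1[C@@H](O)[C@]2(C)[C@@H]3[C@@H]([C@H]2[C@@H](O[Si](C)(C)C(C)(C)C)C[C@H]3C)C1(C)C | intermediate
24 | (1S,3R,4S,5S,10R,11R) six-ring α-diketone cage, C7 bonded to C9, C1 OTBS, C3 methyl | O=C1C(=O)[C@]2(C)[C@@H]3[C@@H]([C@H]2[C@@H](O[Si](C)(C)C(C)(C)C)C[C@H]3C)C1(C)C | intermediate
25 | trimethylsilyldiazomethane | C[Si](C)(C)C=[N+]=[N-] | starting material
26 | C8-trimethylsilyl β-diketone (C8 configuration not defined) | O=C1C([Si](C)(C)C)C(=O)[C@]2(C)[C@@H]3[C@@H]([C@H]2[C@@H](O[Si](C)(C)C(C)(C)C)C[C@H]3C)C1(C)C | intermediate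
27 | (1S,3R,4S,5S,10R,11R) tricyclic C7,C9 β-diketone, C1 OTBS, C3 methyl | O=C1CC(=O)[C@]2(C)[C@@H]3[C@@H]([C@H]2[C@@H](O[Si](C)(C)C(C)(C)C)C[C@H]3C)C1(C)C | intermediate
28 | (9R)-9-hydroxy-7-ketone | O=C1C[C@@H](O)[C@]2(C)[C@@H]3[C@@H]([C@H]2[C@@H](O[Si](C)(C)C(C)(C)C)C[C@H]3C)C1(C)C | intermediate
29 | (7R,9R)-7,9-diol | O[C@@H]1C[C@@H](O)[C@]2(C)[C@@H]3[C@@H]([C@H]2[C@@H](O[Si](C)(C)C(C)(C)C)C[C@H]3C)C1(C)C | intermediate
30 | angelic acid, (Z)-2-methylbut-2-enoic acid | C/C=C(/C)C(=O)O | starting material
31 | (7R,9R)-bis-angelate, C1 OTBS | C/C=C(/C)C(=O)O[C@@H]1C[C@@H](OC(=O)/C(C)=C\C)[C@]2(C)[C@@H]3[C@@H]([C@H]2[C@@H](O[Si](C)(C)C(C)(C)C)C[C@H]3C)C1(C)C | intermediate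
32 | (7R,9R)-bis-angelate, (1S)-C1 alcohol | C/C=C(/C)C(=O)O[C@@H]1C[C@@H](OC(=O)/C(C)=C\C)[C@]2(C)[C@@H]3[C@@H]([C@H]2[C@@H](O)C[C@H]3C)C1(C)C | intermediate
33 | CNP0283599.1, (3R,4S,5S,7R,9R,10R,11R) 7,9-bis-angelate of the C1 ketone | C/C=C(/C)C(=O)O[C@@H]1C[C@@H](OC(=O)/C(C)=C\C)[C@]2(C)[C@@H]3[C@@H]([C@H]2C(=O)C[C@H]3C)C1(C)C | target

Total step count: 21. Longest linear sequence: 20 steps (steps 2 to 21 from 4; equally steps 1 and 3 to 21 from 1).

Steps most likely to fail

1. Step 16 (key step). What may go wrong: migration of a quaternary alkyl carbon (C6 or C10) in place of the acyl carbon, collapse of the adduct to a spiro-epoxide, or a second insertion into the product. Fallback, which closes ring C by an aldol reaction instead of a ring enlargement: it sets out from lactone 20. MeLi (THF, −78 °C) should open the hindered lactone to the hydroxy methyl ketone F1. Dess–Martin oxidation gives the keto aldehyde F2. LiN(SiMe3)2 (THF, −78 °C) enolises the methyl ketone, the only enolisable position, and intramolecular aldol addition to the non-enolisable C9 aldehyde closes the seven-membered ring as the β-hydroxy ketone F3 (C9 epimers), with C8 coming from methyllithium. Dess–Martin oxidation of F3 comes back to the route at β-diketone 27.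

2. Step 7. What may go wrong: oligomerisation of the monoalkylketene, or attack of the C1 silyloxy oxygen on it, outrunning cycloaddition to an alkene that two allylic oxygens make less nucleophilic. Fallback, which uses a keteniminium salt instead of the ketene: it sets out from acid 11. Coupling with pyrrolidine (1-ethyl-3-(3-dimethylaminopropyl)carbodiimide hydrochloride, 1-hydroxybenzotriazole, CH2Cl2) gives the pyrrolidine amide F4. Tf2O and 2,4,6-collidine in 1,2-dichloroethane at 80 °C convert it into the keteniminium triflate F5, a much stronger electrophile, which should cyclise in the same [2+2] sense to the cyclobutaniminium triflate F6. Hydrolysis with aqueous NaHCO3 comes back to the route at cyclobutanone 13.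

3. Step 10. What may go wrong: retro-aldol before the alkoxide is trapped, incomplete enolisation, or intermolecular condensation of the hindered enolate instead of cage closure. Fallback, which generates the enolate reductively under non-basic conditions: it sets out from alcohol 14. Acylation with 2-bromo-2-methylpropanoyl bromide (pyridine, CH2Cl2) gives the bromo ester F7. SmI2 (THF, −78 °C) forms the samarium enolate, and an intramolecular Reformatsky reaction with the C5 ketone gives the hydroxy lactone F8. Acylation with ClC(O)CO2Me (4-(dimethylamino)pyridine, Et3N, CH2Cl2) comes back to the route at oxalate 19.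

Further compounds
F1 | step 16 | hydroxy methyl ketone: C5–C(CH3)2–C(=O)CH3 and C10–CH2OH | CC(=O)C(C)(C)[C@H]1[C@@H]2[C@H](C)C[C@H](O[Si](C)(C)C(C)(C)C)[C@H]1[C@]2(C)CO
F2 | step 16 | keto aldehyde: C5–C(CH3)2–C(=O)CH3 and C10–CHO | CC(=O)C(C)(C)[C@H]1[C@@H]2[C@H](C)C[C@H](O[Si](C)(C)C(C)(C)C)[C@H]1[C@]2(C)C=O
F3 | step 16 | 9-hydroxy-7-ketone with ring C closed (C9 epimers) | O=C1CC(O)[C@]2(C)[C@@H]3[C@@H]([C@H]2[C@@H](O[Si](C)(C)C(C)(C)C)C[C@H]3C)C1(C)C
F4 | step 7 | pyrrolidine amide of acid 11 | O=C(C[C@H](C)C[C@H](O[Si](C)(C)C(C)(C)C)/C=C(\C)CO[Si](C)(C)C(C)(C)C)N1CCCC1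
F5 | step 7 | keteniminium triflate from F4 | C1CC[N+](C1)=C=C[C@H](C)C[C@H](O[Si](C)(C)C(C)(C)C)/C=C(\C)CO[Si](C)(C)C(C)(C)C.[O-]S(=O)(=O)C(F)(F)F
F6 | step 7 | cyclobutaniminium triflate (iminium of 13) | C1CC[N+](C1)=C3[C@@H]2[C@H](C)C[C@H](O[Si](C)(C)C(C)(C)C)[C@H]3[C@]2(C)CO[Si](C)(C)C(C)(C)C.[O-]S(=O)(=O)C(F)(F)F
F7 | step 10 | 2-bromo-2-methylpropanoate of alcohol 14 | O=C1[C@@H]2[C@H](C)C[C@H](O[Si](C)(C)C(C)(C)C)[C@H]1[C@]2(C)COC(=O)C(C)(C)Br
F8 | step 10 | tricyclic hydroxy lactone (free C5 tertiary alcohol) | O=C1OC[C@@]2(C)[C@@H]3[C@@H](O[Si](C)(C)C(C)(C)C)C[C@@H](C)[C@H]2[C@]3(O)C1(C)C
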